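**Retrosynthetic overview**
1. Last step: one-pot removal of six allyl groups (five aryl ethers, one ester). No hydrogenation is used, so both conjugated C=C bonds survive.
2. Key disconnection: the cinnamate Cα=Cβ bond. It is made by an intermolecular Knoevenagel–Doebner (aldol-type) condensation of a coumarin-bearing aryl aldehyde and the malonic half-ester of the (R)-aryllactate.
3. Only ring formed: the coumarin pyranone, closed before the fragment union. A 4,5-bis(allyloxy)salicylaldehyde is O-acylated by an aryloxyacetic acid, then aldol condensation forms C3–C4. The three benzene rings are bought.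
4. Both coumarin precursors come from 3,4-dihydroxybenzaldehyde: allylation/Dakin/ortho-formylation for one, regioselective 4-O-alkylation with tert-butyl bromoacetate for the other.
5. The single stereocentre comes from methyl (R)-glycidate, opened at its CH2 by an aryl Grignard reagent under copper catalysis.

Assumption: the stereocentre in the SMILES reads as R (as in natural rosmarinic acid). Simple reagents such as allyl bromide are named as reagents and carry no number.

**Step 1**
Reactants: 1 3,4-dihydroxybenzaldehyde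
Product: 2 3,4-bis(allyloxy)benzaldehyde
Conditions: allyl bromide (2.5 equiv), K2CO3 (3 equiv), DMF, 60 °C, 4 h
Reagents that add atoms: allyl bromide C=CCBr
Why: Double Williamson ether synthesis (SN2 of both phenoxides on allyl bromide); allyl is used on every OH because it survives acid, amine bases and organometallics and comes off at the end without hydrogenation.

**Step 2**
Reactants: 2 3,4-bis(allyloxy)benzaldehyde
Product: 4 3,4-bis(allyloxy)phenol, via aryl formate 3 (not isolated)
Conditions: 30% aq H2O2 (1.3 equiv), H2SO4 (cat.), MeOH, rt, 14 h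
Reagents that add atoms: hydrogen peroxide OO
Why: Acid-catalysed Dakin-type (Baeyer–Villiger) oxidation in which the electron-rich aryl group migrates to oxygen and methanol cleaves the formate, while metal-free H2O2 leaves the unactivated allyl C=C bonds alone.

**Step 3**
Reactants: 4 3,4-bis(allyloxy)phenol
Product: 6 4,5-bis(allyloxy)-2-hydroxybenzaldehyde, via salicyl alcohol 5 (not isolated)
Conditions: MgCl2 (2 equiv), Et3N (4 equiv), paraformaldehyde (6 equiv), MeCN, reflux, 3 h; 1 M HCl work-up
Reagents that add atoms: paraformaldehyde (reacts as formaldehyde) C=O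
Why: Casnati–Skattebøl ortho-formylation, in which the magnesium phenoxide delivers formaldehyde only to an ortho carbon, the open position wins over the crowded one between two oxygens, and a second formaldehyde oxidises the salicyl alcohol by hydride transfer.

**Step 4**
Reactants: 1 3,4-dihydroxybenzaldehyde; 7 tert-butyl bromoacetate
Product: 8 tert-butyl 2-(4-formyl-2-hydroxyphenoxy)acetate
Conditions: 7 (1.05 equiv), NaHCO3 (1.5 equiv), DMF, 40 °C, 20 h
Reagents that add atoms: none
Why: Regioselective Williamson etherification, because NaHCO3 ionises only the more acidic 4-OH (para to the formyl group) and the bulky tert-butyl ester keeps the neighbouring free 3-OH from lactonising.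

**Step 5**
Reactants: 8 tert-butyl 2-(4-formyl-2-hydroxyphenoxy)acetate
Product: 9 tert-butyl 2-[2-(allyloxy)-4-formylphenoxy]acetate
Conditions: allyl bromide (1.3 equiv), K2CO3 (1.5 equiv), DMF, rt, 6 h
Reagents that add atoms: allyl bromide C=CCBr
Why: Williamson ether synthesis on the remaining phenol, fast enough at room temperature that the tert-butyl ester and the aldehyde are untouched.

**Step 6**
Reactants: 9 tert-butyl 2-[2-(allyloxy)-4-formylphenoxy]acetate
Product: 10 2-[2-(allyloxy)-4-formylphenoxy]acetic acid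
Conditions: TFA/CH2Cl2 1:3, rt, 3 h
Reagents that add atoms: none
Why: Acidolysis of the tert-butyl ester (E1 loss of the tert-butyl cation as isobutene), to which the aryl allyl ether and the aldehyde are inert.

**Step 7**
Reactants: 6 4,5-bis(allyloxy)-2-hydroxybenzaldehyde; 10 2-[2-(allyloxy)-4-formylphenoxy]acetic acid
Product: 13 3-(allyloxy)-4-{[6,7-bis(allyloxy)-2-oxo-2H-chromen-3-yl]oxy}benzaldehyde, via aryl ester 11 (not isolated), via aldol lactone 12 (not isolated)
Conditions: EDC·HCl (1.5 equiv), DMAP (0.2 equiv), 4 Å molecular sieves, CH2Cl2 (0.05 M), 0 °C to rt, 3 h; then DBU (2 equiv), rt, 6 h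
Reagents that add atoms: none
Why: Steglich esterification of the salicylaldehyde OH followed by a DBU-promoted aldol condensation (Perkin/Knoevenagel-type coumarin synthesis), in which the activated OCH2 attacks the ortho formyl group through a six-membered ring far faster than any remote formyl group, and E1cB loss of water gives the pyranone.

**Step 8**
Reactants: 14 4-bromocatechol
Product: 15 1,2-bis(allyloxy)-4-bromobenzene
Conditions: allyl bromide (2.5 equiv), K2CO3 (3 equiv), DMF, 60 °C, 4 h
Reagents that add atoms: allyl bromide C=CCBr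
Why: Double Williamson ether synthesis; the aryl bromide is inert to these SN2 conditions.

**Step 9**
Reactants: 15 1,2-bis(allyloxy)-4-bromobenzene; 16 methyl (R)-glycidate (methyl (2R)-oxirane-2-carboxylate)
Product: 18 methyl (2R)-3-[3,4-bis(allyloxy)phenyl]-2-hydroxypropanoate, via aryl Grignard reagent 17 (not isolated)
Conditions: 15 (1.3 equiv), Mg turnings, THF, 40 °C; then slow addition to 16 and CuBr·SMe2 (15 mol%), THF, −40 to −20 °C; aq NH4Cl
Reagents that add atoms: none
Why: Copper-catalysed SN2 epoxide opening by the Grignard reagent takes place at the unsubstituted CH2 faster than ester addition at −40 °C, so the C–O bond at the stereocentre is never broken and the R configuration of the glycidate is carried into the hydroxy ester.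

**Step 10**
Reactants: 18 methyl (2R)-3-[3,4-bis(allyloxy)phenyl]-2-hydroxypropanoate
Product: 19 (2R)-3-[3,4-bis(allyloxy)phenyl]-2-hydroxypropanoic acid
Conditions: LiOH (2 equiv), THF/H2O 3:1, 0 °C, 2 h; then 1 M HCl to pH 2
Reagents that add atoms: lithium hydroxide [Li+].[OH-]
Why: Ester saponification (BAc2) at 0 °C, where the carboxylate formed shuts down enolisation so the R stereocentre is not eroded.

**Step 11**
Reactants: 19 (2R)-3-[3,4-bis(allyloxy)phenyl]-2-hydroxypropanoic acid
Product: 20 allyl (2R)-3-[3,4-bis(allyloxy)phenyl]-2-hydroxypropanoate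
Conditions: allyl bromide (1.2 equiv), KHCO3 (1.5 equiv), DMF, rt, 12 h
Reagents that add atoms: allyl bromide C=CCBr
Why: SN2 O-alkylation of the carboxylate, since KHCO3 ionises only the acid and the secondary alcohol stays free for the next step.

**Step 12**
Reactants: 20 allyl (2R)-3-[3,4-bis(allyloxy)phenyl]-2-hydroxypropanoate; 21 Meldrum's acid (2,2-dimethyl-1,3-dioxane-4,6-dione)
Product: 22 3-{[(2R)-1-(allyloxy)-3-[3,4-bis(allyloxy)phenyl]-1-oxopropan-2-yl]oxy}-3-oxopropanoic acid (malonic half-ester of 20)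
Conditions: 21 (1.2 equiv), toluene, 110 °C, 4 h
Reagents that add atoms: none
Why: Thermal alcoholysis of Meldrum's acid (O-acylation with loss of acetone) gives the malonic half-ester directly without touching the stereocentre, and 110 °C is well below the temperature of the aryl allyl ether Claisen rearrangement.

**Step 13 (key step)**
Reactants: 13 3-(allyloxy)-4-{[6,7-bis(allyloxy)-2-oxo-2H-chromen-3-yl]oxy}benzaldehyde; 22 malonic half-ester of 20
Product: 24 allyl (2R)-3-[3,4-bis(allyloxy)phenyl]-2-{[(2E)-3-(3-(allyloxy)-4-{[6,7-bis(allyloxy)-2-oxo-2H-chromen-3-yl]oxy}phenyl)prop-2-enoyl]oxy}propanoate (hexa-allyl target), via aldol adduct 23 (not isolated)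
Conditions: 22 (1.3 equiv), pyridine, piperidine (0.2 equiv), 55 °C, 18 h
Reagents that add atoms: none
Why: Knoevenagel–Doebner condensation, in which the enolised malonic half-ester adds to the aryl aldehyde in an intermolecular aldol-type step, the adduct loses water and CO2 to give only the E-cinnamate, and the weak amine bases do not deprotonate the acyloxy-bearing carbon, so R is retained.

**Step 14**
Reactants: 24 hexa-allyl target
Product: 25 (2R)-3-(3,4-dihydroxyphenyl)-2-{[(2E)-3-{4-[(6,7-dihydroxy-2-oxo-2H-chromen-3-yl)oxy]-3-hydroxyphenyl}prop-2-enoyl]oxy}propanoic acid (CNP0318082.1)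
Conditions: Pd(PPh3)4 (10 mol%), morpholine (18 equiv), degassed THF, Ar, rt, 3 h; then 1 M HCl, EtOAc; reversed-phase chromatography
Reagents that add atoms: none
Why: Tsuji–Trost-type allyl transfer, in which zerovalent palladium ionises the five aryl allyl ethers and the allyl ester to π-allyl complexes that morpholine captures irreversibly, leaving the cinnamate and coumarin C=C bonds, the lactone, the ester and the stereocentre untouched.

**Compound list**
1 | 3,4-dihydroxybenzaldehyde | O=Cc1ccc(O)c(O)c1 | starting material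
2 | 3,4-bis(allyloxy)benzaldehyde | O=Cc1ccc(OCC=C)c(OCC=C)c1 | intermediate
3 | 3,4-bis(allyloxy)phenyl formate (not isolated) | O=COc1ccc(OCC=C)c(OCC=C)c1 | intermediate
4 | 3,4-bis(allyloxy)phenol | Oc1ccc(OCC=C)c(OCC=C)c1 | intermediate
5 | 4,5-bis(allyloxy)-2-(hydroxymethyl)phenol, present as its magnesium salt (not isolated) | OCc1cc(OCC=C)c(OCC=C)cc1O | intermediate
6 | 4,5-bis(allyloxy)-2-hydroxybenzaldehyde | O=Cc1cc(OCC=C)c(OCC=C)cc1O | intermediate
7 | tert-butyl bromoacetate | CC(C)(C)OC(=O)CBr | starting material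
8 | tert-butyl 2-(4-formyl-2-hydroxyphenoxy)acetate | O=Cc1ccc(OCC(=O)OC(C)(C)C)c(O)c1 | intermediate
9 | tert-butyl 2-[2-(allyloxy)-4-formylphenoxy]acetate | O=Cc1ccc(OCC(=O)OC(C)(C)C)c(OCC=C)c1 | intermediate
10 | 2-[2-(allyloxy)-4-formylphenoxy]acetic acid | O=Cc1ccc(OCC(=O)O)c(OCC=C)c1 | intermediate
11 | 4,5-bis(allyloxy)-2-formylphenyl 2-[2-(allyloxy)-4-formylphenoxy]acetate (not isolated) | O=Cc1ccc(OCC(=O)Oc2cc(OCC=C)c(OCC=C)cc2C=O)c(OCC=C)c1 | intermediate
12 | 3-(allyloxy)-4-{[6,7-bis(allyloxy)-4-hydroxy-2-oxochroman-3-yl]oxy}benzaldehyde, diastereomer mixture (not isolated) | O=Cc1ccc(OC2C(O)c3cc(OCC=C)c(OCC=C)cc3OC2=O)c(OCC=C)c1 | intermediate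
13 | 3-(allyloxy)-4-{[6,7-bis(allyloxy)-2-oxo-2H-chromen-3-yl]oxy}benzaldehyde | O=Cc1ccc(Oc2cc3cc(OCC=C)c(OCC=C)cc3oc2=O)c(OCC=C)c1 | intermediate
14 | 4-bromocatechol (4-bromobenzene-1,2-diol) | Oc1ccc(Br)cc1O | starting material
15 | 1,2-bis(allyloxy)-4-bromobenzene | C=CCOc1ccc(Br)cc1OCC=C | intermediate
16 | methyl (2R)-oxirane-2-carboxylate (methyl (R)-glycidate) | COC(=O)[C@H]1CO1 | starting material
17 | [3,4-bis(allyloxy)phenyl]magnesium bromide (not isolated) | Br[Mg]c1ccc(OCC=C)c(OCC=C)c1 | intermediate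
18 | methyl (2R)-3-[3,4-bis(allyloxy)phenyl]-2-hydroxypropanoate | COC(=O)[C@H](O)Cc1ccc(OCC=C)c(OCC=C)c1 | intermediate
19 | (2R)-3-[3,4-bis(allyloxy)phenyl]-2-hydroxypropanoic acid | OC(=O)[C@H](O)Cc1ccc(OCC=C)c(OCC=C)c1 | intermediate
20 | allyl (2R)-3-[3,4-bis(allyloxy)phenyl]-2-hydroxypropanoate | C=CCOC(=O)[C@H](O)Cc1ccc(OCC=C)c(OCC=C)c1 | intermediate
21 | Meldrum's acid (2,2-dimethyl-1,3-dioxane-4,6-dione) | CC1(C)OC(=O)CC(=O)O1 | starting material
22 | 3-{[(2R)-1-(allyloxy)-3-[3,4-bis(allyloxy)phenyl]-1-oxopropan-2-yl]oxy}-3-oxopropanoic acid | OC(=O)CC(=O)O[C@H](Cc1ccc(OCC=C)c(OCC=C)c1)C(=O)OCC=C | intermediate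
23 | β-hydroxy malonic half-ester from 13 and 22, R at the lactate carbon, mixture at the two new carbons (not isolated) | OC(=O)C(C(O)c1ccc(Oc2cc3cc(OCC=C)c(OCC=C)cc3oc2=O)c(OCC=C)c1)C(=O)O[C@H](Cc1ccc(OCC=C)c(OCC=C)c1)C(=O)OCC=C | intermediate
24 | allyl (2R)-3-[3,4-bis(allyloxy)phenyl]-2-{[(2E)-3-(3-(allyloxy)-4-{[6,7-bis(allyloxy)-2-oxo-2H-chromen-3-yl]oxy}phenyl)prop-2-enoyl]oxy}propanoate | O=C(/C=C/c1ccc(Oc2cc3cc(OCC=C)c(OCC=C)cc3oc2=O)c(OCC=C)c1)O[C@H](Cc1ccc(OCC=C)c(OCC=C)c1)C(=O)OCC=C | intermediate
25 | (2R)-3-(3,4-dihydroxyphenyl)-2-{[(2E)-3-{4-[(6,7-dihydroxy-2-oxo-2H-chromen-3-yl)oxy]-3-hydroxyphenyl}prop-2-enoyl]oxy}propanoic acid | O=C(/C=C/c1ccc(Oc2cc3cc(O)c(O)cc3oc2=O)c(O)c1)O[C@H](Cc1ccc(O)c(O)c1)C(=O)O | target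

**Total step count:** 14. **Longest linear sequence:** 7 (steps 8, 9, 10, 11, 12, 13, 14, from 4-bromocatechol).

**Three steps most likely to fail**

**Step 9.**
- Risks: the Grignard reagent may attack the ester. Magnesium bromide may open the epoxide to a bromohydrin. Magnesium metal may nibble at the allyl ethers.
- The fallback sets out from 15 and comes back at 19. It makes the C–C bond on an epoxide that carries no ester and installs the acid later.
- Bromine–lithium exchange of 15 with n-BuLi (THF, −78 °C) gives [3,4-bis(allyloxy)phenyl]lithium F1.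
- Under BF3·OEt2 activation, F1 opens commercial tert-butyldimethylsilyl (R)-glycidyl ether at its CH2 terminus. This gives (2R)-1-[3,4-bis(allyloxy)phenyl]-3-[(tert-butyldimethylsilyl)oxy]propan-2-ol F2.
- TBAF in THF then gives (2R)-3-[3,4-bis(allyloxy)phenyl]propane-1,2-diol F3.
- TEMPO/PhI(OAc)2 in MeCN–H2O oxidises only the primary alcohol to the acid 19. The carbinol stereocentre is untouched throughout.

**Step 13.**
- Risks: the precious half-ester may decarboxylate to the acetate before it condenses, or the condensation may stall on the bulky partners.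
- The fallback sets out from 13, uses alcohol 20, and comes back at 24. It moves the fragment union from the C=C bond to the ester C–O bond.
- 13 is condensed with cheap malonic acid (pyridine, cat. piperidine, 85 °C).
- The 2-[3-(allyloxy)-4-{[6,7-bis(allyloxy)-2-oxo-2H-chromen-3-yl]oxy}benzylidene]malonic acid F4 so formed loses CO2 in the hot pyridine. This gives (2E)-3-(3-(allyloxy)-4-{[6,7-bis(allyloxy)-2-oxo-2H-chromen-3-yl]oxy}phenyl)prop-2-enoic acid F5.
- Steglich esterification of F5 with 20 (EDC·HCl, DMAP, CH2Cl2, 0 °C to rt) gives 24. The stereocentre is retained because only the O–H bond of 20 reacts.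

**Step 14.**
- Risks: removal of six allyl groups may be incomplete, and the air-sensitive polyphenolic acid may be lost in the amine medium.
- The fallback sets out from 13 and 22 and comes back at 25. It deprotects the two robust halves before they are joined, so the full molecule never sees a deprotection.
- Pd(PPh3)4/morpholine in THF converts 13 into 4-[(6,7-dihydroxy-2-oxo-2H-chromen-3-yl)oxy]-3-hydroxybenzaldehyde F6.
- The same conditions convert 22 into (2R)-2-[(carboxyacetyl)oxy]-3-(3,4-dihydroxyphenyl)propanoic acid F7.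
- Knoevenagel–Doebner condensation of F6 and F7 follows (pyridine, cat. piperidine, Ar, 50 °C). It passes through the unprotected β-hydroxy malonic half-ester F8 and gives 25 directly on acidification.

**Further compounds**
F1 | step 9 | [3,4-bis(allyloxy)phenyl]lithium | [Li]c1ccc(OCC=C)c(OCC=C)c1
F2 | step 9 | (2R)-1-[3,4-bis(allyloxy)phenyl]-3-[(tert-butyldimethylsilyl)oxy]propan-2-ol | CC(C)(C)[Si](C)(C)OC[C@H](O)Cc1ccc(OCC=C)c(OCC=C)c1
F3 | step 9 | (2R)-3-[3,4-bis(allyloxy)phenyl]propane-1,2-diol | OC[C@H](O)Cc1ccc(OCC=C)c(OCC=C)c1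
F4 | step 13 | 2-[3-(allyloxy)-4-{[6,7-bis(allyloxy)-2-oxo-2H-chromen-3-yl]oxy}benzylidene]malonic acid | OC(=O)C(=Cc1ccc(Oc2cc3cc(OCC=C)c(OCC=C)cc3oc2=O)c(OCC=C)c1)C(=O)O
F5 | step 13 | (2E)-3-(3-(allyloxy)-4-{[6,7-bis(allyloxy)-2-oxo-2H-chromen-3-yl]oxy}phenyl)prop-2-enoic acid | OC(=O)/C=C/c1ccc(Oc2cc3cc(OCC=C)c(OCC=C)cc3oc2=O)c(OCC=C)c1
F6 | step 14 | 4-[(6,7-dihydroxy-2-oxo-2H-chromen-3-yl)oxy]-3-hydroxybenzaldehyde | O=Cc1ccc(Oc2cc3cc(O)c(O)cc3oc2=O)c(O)c1
F7 | step 14 | (2R)-2-[(carboxyacetyl)oxy]-3-(3,4-dihydroxyphenyl)propanoic acid | OC(=O)CC(=O)O[C@H](Cc1ccc(O)c(O)c1)C(=O)O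
F8 | step 14 | unprotected β-hydroxy malonic half-ester from F6 and F7, R at the lactate carbon, mixture at the two new carbons | OC(=O)C(C(O)c1ccc(Oc2cc3cc(O)c(O)cc3oc2=O)c(O)c1)C(=O)O[C@H](Cc1ccc(O)c(O)c1)C(=O)O
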